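**Retrosynthetic overview**

1. Confluentic acid is a depside: ring A (2-hydroxy-4-methoxybenzoyl; C1 bears the ester carbonyl, C6 bears CH2–CO–C5H11) is esterified to O-4 of ring B (2-methoxy-6-pentylbenzoic acid). The plan rests on the ring A C6–CH2 bond. This CH2 sits between the arene and the chain ketone and ortho to the C1 carbonyl, so a ring A acid that already carried the keto chain would close to an isocoumarin on activation; the chain is therefore attached last.
2. Last C–C disconnection: the C6–CH2 bond, made on the finished depside by nickel-electrocatalytic decarboxylative sp2–sp3 coupling of the ring A aryl bromide with the N-acyloxyphthalimide of dioxolane-masked 3-oxooctanoic acid (from ethyl 3-oxooctanoate).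
3. Depside C(=O)–O disconnection: 2-(benzyloxy)-6-bromo-4-methoxybenzoic acid (from 1-bromo-3,5-dimethoxybenzene) and benzyl 4-hydroxy-2-methoxy-6-pentylbenzoate (from olivetol).
4. No ring is constructed: both benzene rings are bought, and the only ring made on the way is the temporary dioxolane.
5. End game: hydrolysis of the ketal, then one hydrogenolysis of the benzyl ether and the benzyl ester.

Key step: step 15

Remark: the target has no stereocentre and no stereogenic double bond, so no step has to set configuration; simple commercial reagents (BnBr, MeI, ethylene glycol, N-hydroxyphthalimide and the like) are not numbered.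

**Ring A acid**

Step 1
Reactants: 1 1-bromo-3,5-dimethoxybenzene
Product: 3 2-bromo-4,6-dimethoxybenzaldehyde, via iminium chloride 2 (not isolated)
Conditions: POCl3, DMF, 0 °C to 90 °C; then ice-water
Reagents that add atoms: N,N-dimethylformamide CN(C)C=O; water O
Why: Vilsmeier–Haack formylation: the chloroiminium ion attacks the carbon para to one methoxy group and ortho to the other (next to bromine), the carbon between the two methoxy groups being more crowded, and water hydrolyses iminium salt 2 to the aldehyde.

Step 2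
Reactants: 3 2-bromo-4,6-dimethoxybenzaldehyde
Product: 5 2-bromo-6-hydroxy-4-methoxybenzaldehyde, via aryloxydichloroborane 4 (not isolated)
Conditions: BCl3, CH2Cl2, −78 °C to 0 °C; then H2O
Reagents that add atoms: none
Why: Chelation-directed Lewis acid ether cleavage: BCl3 bridges the aldehyde oxygen and the ortho methoxy oxygen, so chloride removes only that methyl group (SN2 at methyl) and the para methoxy group should stay.

Step 3
Reactants: 5 2-bromo-6-hydroxy-4-methoxybenzaldehyde
Product: 6 2-(benzyloxy)-6-bromo-4-methoxybenzaldehyde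
Conditions: BnBr, K2CO3, DMF, rt to 50 °C
Reagents that add atoms: benzyl bromide BrCc1ccccc1
Why: Williamson ether synthesis: the phenoxide, once freed from its hydrogen bond to the aldehyde by carbonate in DMF, is alkylated by the reactive benzylic bromide.

Step 4
Reactants: 6 2-(benzyloxy)-6-bromo-4-methoxybenzaldehyde
Product: 7 2-(benzyloxy)-6-bromo-4-methoxybenzoic acid
Conditions: NaClO2, NaH2PO4, 2-methyl-2-butene, t-BuOH/H2O, rt
Reagents that add atoms: sodium chlorite [Na+].[O-]Cl=O
Why: Pinnick oxidation: chlorous acid adds to the aldehyde and fragments to the acid, and the hypochlorous acid formed is trapped by 2-methyl-2-butene so that the electron-rich ring and the benzyl ether are not chlorinated.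

**Ring B phenol**

Step 5
Reactants: 8 olivetol (5-pentylbenzene-1,3-diol)
Product: 10 2,4-dihydroxy-6-pentylbenzaldehyde, via iminium chloride 9 (not isolated)
Conditions: POCl3, DMF, 0 °C to rt; then H2O, 50 °C
Reagents that add atoms: N,N-dimethylformamide CN(C)C=O; water O
Why: Vilsmeier–Haack formylation of the resorcinol: attack at C4 of olivetol (para to one hydroxyl, ortho to the other) is preferred over the doubly flanked C2 between the two hydroxyls.

Step 6
Reactants: 10 2,4-dihydroxy-6-pentylbenzaldehyde
Product: 11 4-(benzyloxy)-2-hydroxy-6-pentylbenzaldehyde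
Conditions: BnBr (1.05 equiv), KHCO3, MeCN, 60 °C
Reagents that add atoms: benzyl bromide BrCc1ccccc1
Why: Regioselective Williamson etherification: the 4-hydroxyl para to the aldehyde is the more acidic and is free, whereas the 2-hydroxyl is locked in a hydrogen bond to the aldehyde, so the weak base and one equivalent of BnBr should alkylate O-4 only.

Step 7
Reactants: 11 4-(benzyloxy)-2-hydroxy-6-pentylbenzaldehyde
Product: 12 4-(benzyloxy)-2-methoxy-6-pentylbenzaldehyde
Conditions: MeI, K2CO3, DMF, 40 °C
Reagents that add atoms: iodomethane CI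
Why: Williamson methylation of the remaining chelated phenol, which the stronger base and the small electrophile in warm DMF should drive to completion.

Step 8
Reactants: 12 4-(benzyloxy)-2-methoxy-6-pentylbenzaldehyde
Product: 13 4-(benzyloxy)-2-methoxy-6-pentylbenzoic acid
Conditions: NaClO2, NaH2PO4, 2-methyl-2-butene, t-BuOH/H2O, rt
Reagents that add atoms: sodium chlorite [Na+].[O-]Cl=O
Why: Pinnick oxidation of the fully O-protected aldehyde, with the alkene scavenger protecting the electron-rich ring from hypochlorous acid.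

Step 9
Reactants: 13 4-(benzyloxy)-2-methoxy-6-pentylbenzoic acid
Product: 14 4-hydroxy-2-methoxy-6-pentylbenzoic acid
Conditions: H2 (1 atm), 10% Pd/C, EtOAc, rt
Reagents that add atoms: none
Why: Catalytic hydrogenolysis of the aryl benzyl ether on palladium; the acid, the methyl ether and the alkyl chain are inert.

Step 10
Reactants: 14 4-hydroxy-2-methoxy-6-pentylbenzoic acid
Product: 15 benzyl 4-hydroxy-2-methoxy-6-pentylbenzoate
Conditions: BnBr (1.0 equiv), KHCO3, DMF, rt
Reagents that add atoms: benzyl bromide BrCc1ccccc1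
Why: Chemoselective carboxylate O-alkylation (SN2): hydrogencarbonate deprotonates the carboxylic acid but not the phenol, so the benzyl ester should form with the 4-hydroxyl left free.

**Depside bromide**

Step 11
Reactants: 7 2-(benzyloxy)-6-bromo-4-methoxybenzoic acid; 15 benzyl 4-hydroxy-2-methoxy-6-pentylbenzoate
Product: 17 benzyl 4-{[2-(benzyloxy)-6-bromo-4-methoxybenzoyl]oxy}-2-methoxy-6-pentylbenzoate, via acid chloride 16 (not isolated)
Conditions: (COCl)2, DMF (cat.), CH2Cl2, 0 °C to rt, concentrate; then 15, Et3N, DMAP (cat.), CH2Cl2, 0 °C to rt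
Reagents that add atoms: none
Why: Acid chloride formation followed by DMAP-catalysed acylation (addition–elimination) of the only free hydroxyl of 15; the acid carries no keto chain at this stage, so its activation cannot end in an isocoumarin.

**Redox-active ester**

Step 12
Reactants: 18 ethyl 3-oxooctanoate
Product: 19 ethyl 2-(2-pentyl-1,3-dioxolan-2-yl)acetate
Conditions: ethylene glycol, p-TsOH·H2O (cat.), toluene, reflux, Dean–Stark
Reagents that add atoms: ethylene glycol OCCO
Why: Acid-catalysed ketalisation with azeotropic removal of water; only the ketone carbonyl reacts, the ester being much less electrophilic.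

Step 13
Reactants: 19 ethyl 2-(2-pentyl-1,3-dioxolan-2-yl)acetate
Product: 20 2-(2-pentyl-1,3-dioxolan-2-yl)acetic acid
Conditions: LiOH, THF/H2O, rt; then 1 M HCl to pH 4, 0 °C
Reagents that add atoms: lithium hydroxide [Li+].[OH-]
Why: Saponification (base-mediated acyl substitution); the dioxolane is stable to base, and a cold, weakly acidic work-up should spare the ketal.

Step 14
Reactants: 20 2-(2-pentyl-1,3-dioxolan-2-yl)acetic acid
Product: 21 1,3-dioxoisoindolin-2-yl 2-(2-pentyl-1,3-dioxolan-2-yl)acetate
Conditions: N-hydroxyphthalimide, DIC, DMAP (cat.), CH2Cl2, rt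
Reagents that add atoms: N-hydroxyphthalimide O=C1c2ccccc2C(=O)N1O
Why: Carbodiimide (Steglich-type) esterification gives the redox-active ester under neutral conditions that leave the ketal untouched.

**Key coupling and end game**

Step 15
Reactants: 17 benzyl 4-{[2-(benzyloxy)-6-bromo-4-methoxybenzoyl]oxy}-2-methoxy-6-pentylbenzoate; 21 1,3-dioxoisoindolin-2-yl 2-(2-pentyl-1,3-dioxolan-2-yl)acetate
Product: 22 benzyl 4-({2-(benzyloxy)-4-methoxy-6-[(2-pentyl-1,3-dioxolan-2-yl)methyl]benzoyl}oxy)-2-methoxy-6-pentylbenzoate
Conditions: 21 (2.5 equiv), NiCl2·6H2O (20 mol %), 2,2'-bipyridine (20 mol %), AgNO3 (0.5 equiv), LiCl, NMP, Mg anode, reticulated vitreous carbon cathode, constant current, rt, undivided cell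
Reagents that add atoms: none
Why: Cathodic reduction at the silver-coated carbon surface gives zerovalent nickel, which inserts into the ring A C6–Br bond to give a divalent arylnickel bromide; 21 takes up one electron and fragments to phthalimide anion, CO2 and the primary (2-pentyl-1,3-dioxolan-2-yl)methyl radical, which the arylnickel captures to give a trivalent aryl(alkyl)nickel species that reductively eliminates the C6–CH2 bond. The closest known reaction type is the nickel-electrocatalytic decarboxylative sp2–sp3 coupling of N-acyloxyphthalimides with aryl halides, used here on a new substrate. No ring is closed and no stereocentre is formed. The step needs insertion into C–Br instead of the acyl C–O bond of the aryl ester or the benzylic C–O bonds, and coupling instead of hydrodebromination; the weak C–Br bond ortho to the carbonyl, room temperature and the excess of 21 should secure this. The radical carbon has no β-hydrogen (its neighbour is the fully substituted ketal carbon), so β-hydride loss is excluded, and the medium is neutral and free of enolates, so the depside ester and the masked ketone should stay untouched.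

Step 16
Reactants: 22 benzyl 4-({2-(benzyloxy)-4-methoxy-6-[(2-pentyl-1,3-dioxolan-2-yl)methyl]benzoyl}oxy)-2-methoxy-6-pentylbenzoate
Product: 23 benzyl 4-{[2-(benzyloxy)-4-methoxy-6-(2-oxoheptyl)benzoyl]oxy}-2-methoxy-6-pentylbenzoate
Conditions: 1 M aq. HCl, THF, rt
Reagents that add atoms: water O
Why: Acid-catalysed ketal hydrolysis through the oxocarbenium ion; dilute acid at room temperature should leave the benzyl ether, the benzyl ester and the shielded 2,6-disubstituted aryl ester intact.

Step 17
Reactants: 23 benzyl 4-{[2-(benzyloxy)-4-methoxy-6-(2-oxoheptyl)benzoyl]oxy}-2-methoxy-6-pentylbenzoate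
Product: 24 confluentic acid
Conditions: H2 (1 atm), 10% Pd/C, EtOAc, rt
Reagents that add atoms: none
Why: Palladium-catalysed hydrogenolysis cleaves the benzyl ether and the benzyl ester in one neutral operation that should neither reduce the non-conjugated ketone nor disturb the depside ester.

**Compound list**

1 | 1-bromo-3,5-dimethoxybenzene | COc1cc(Br)cc(OC)c1 | starting material
2 | N-[(2-bromo-4,6-dimethoxyphenyl)methylidene]-N-methylmethanaminium chloride | C[N+](C)=Cc1c(Br)cc(OC)cc1OC.[Cl-] | intermediate (not isolated)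
3 | 2-bromo-4,6-dimethoxybenzaldehyde | O=Cc1c(Br)cc(OC)cc1OC | intermediate
4 | 2-bromo-6-[(dichloroboranyl)oxy]-4-methoxybenzaldehyde | O=Cc1c(Br)cc(OC)cc1OB(Cl)Cl | intermediate (not isolated)
5 | 2-bromo-6-hydroxy-4-methoxybenzaldehyde | O=Cc1c(Br)cc(OC)cc1O | intermediate
6 | 2-(benzyloxy)-6-bromo-4-methoxybenzaldehyde | O=Cc1c(Br)cc(OC)cc1OCc1ccccc1 | intermediate
7 | 2-(benzyloxy)-6-bromo-4-methoxybenzoic acid | OC(=O)c1c(Br)cc(OC)cc1OCc1ccccc1 | intermediate
8 | olivetol (5-pentylbenzene-1,3-diol) | CCCCCc1cc(O)cc(O)c1 | starting material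
9 | N-[(2,4-dihydroxy-6-pentylphenyl)methylidene]-N-methylmethanaminium chloride | CCCCCc1cc(O)cc(O)c1C=[N+](C)C.[Cl-] | intermediate (not isolated)
10 | 2,4-dihydroxy-6-pentylbenzaldehyde | CCCCCc1cc(O)cc(O)c1C=O | intermediate
11 | 4-(benzyloxy)-2-hydroxy-6-pentylbenzaldehyde | CCCCCc1cc(OCc2ccccc2)cc(O)c1C=O | intermediate
12 | 4-(benzyloxy)-2-methoxy-6-pentylbenzaldehyde | CCCCCc1cc(OCc2ccccc2)cc(OC)c1C=O | intermediate
13 | 4-(benzyloxy)-2-methoxy-6-pentylbenzoic acid | CCCCCc1cc(OCc2ccccc2)cc(OC)c1C(=O)O | intermediate
14 | 4-hydroxy-2-methoxy-6-pentylbenzoic acid | CCCCCc1cc(O)cc(OC)c1C(=O)O | intermediate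
15 | benzyl 4-hydroxy-2-methoxy-6-pentylbenzoate | CCCCCc1cc(O)cc(OC)c1C(=O)OCc1ccccc1 | intermediate
16 | 2-(benzyloxy)-6-bromo-4-methoxybenzoyl chloride | O=C(Cl)c1c(Br)cc(OC)cc1OCc1ccccc1 | intermediate (not isolated)
17 | benzyl 4-{[2-(benzyloxy)-6-bromo-4-methoxybenzoyl]oxy}-2-methoxy-6-pentylbenzoate | CCCCCc1cc(OC(=O)c2c(Br)cc(OC)cc2OCc2ccccc2)cc(OC)c1C(=O)OCc1ccccc1 | intermediate
18 | ethyl 3-oxooctanoate | CCCCCC(=O)CC(=O)OCC | starting material
19 | ethyl 2-(2-pentyl-1,3-dioxolan-2-yl)acetate | CCCCCC1(CC(=O)OCC)OCCO1 | intermediate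
20 | 2-(2-pentyl-1,3-dioxolan-2-yl)acetic acid | CCCCCC1(CC(=O)O)OCCO1 | intermediate
21 | 1,3-dioxoisoindolin-2-yl 2-(2-pentyl-1,3-dioxolan-2-yl)acetate | CCCCCC1(CC(=O)ON2C(=O)c3ccccc3C2=O)OCCO1 | intermediate
22 | benzyl 4-({2-(benzyloxy)-4-methoxy-6-[(2-pentyl-1,3-dioxolan-2-yl)methyl]benzoyl}oxy)-2-methoxy-6-pentylbenzoate | CCCCCC1(Cc2cc(OC)cc(OCc3ccccc3)c2C(=O)Oc2cc(CCCCC)c(C(=O)OCc3ccccc3)c(OC)c2)OCCO1 | intermediate
23 | benzyl 4-{[2-(benzyloxy)-4-methoxy-6-(2-oxoheptyl)benzoyl]oxy}-2-methoxy-6-pentylbenzoate | CCCCCC(=O)Cc1cc(OC)cc(OCc2ccccc2)c1C(=O)Oc1cc(CCCCC)c(C(=O)OCc2ccccc2)c(OC)c1 | intermediate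
24 | confluentic acid | CCCCCC(=O)Cc1cc(OC)cc(O)c1C(=O)Oc1cc(CCCCC)c(C(=O)O)c(OC)c1 | target

**Step count**

Total: 17 steps. Longest linear sequence: 10 steps (steps 5 to 10, then 11, 15, 16 and 17).

**Steps most likely to fail**

Step 15. Hydrodebromination of the arylnickel intermediate, or reduction and dimerisation of the radical, may outrun radical capture at the ortho-substituted nickel centre, since the radical carbon is neopentyl-like. The fallback sets out from 17 and returns at 23, bypassing step 16. Suzuki–Miyaura coupling of 17 with commercial (E)-hept-1-en-1-ylboronic acid pinacol ester (Pd(dppf)Cl2, CsF, dioxane, 80 °C) should give the styrene benzyl 4-({2-(benzyloxy)-6-[(1E)-hept-1-en-1-yl]-4-methoxybenzoyl}oxy)-2-methoxy-6-pentylbenzoate F1. Tsuji–Wacker oxidation (PdCl2, CuCl, O2, DMF/H2O, rt) is then expected to deliver oxygen to the alkene carbon remote from the ring, because hydroxypalladation of a β-alkylstyrene places palladium on the benzylic carbon, and so to give ketone 23.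

Step 16. Once the ketone is unveiled under acid, acyl transfer from the activated aryl ester to the enol oxygen (cyclisation with expulsion of the ring B phenol) may compete with simple ketal hydrolysis. The fallback sets out from 18 (and uses 17) and returns at 24; it carries the ketone as a ketal that falls in the final neutral hydrogenolysis, so no acid step is needed.
- Ketalisation of 18 with 1,2-benzenedimethanol (p-TsOH, toluene, Dean–Stark) should give ethyl 2-(3-pentyl-1,5-dihydro-3H-2,4-benzodioxepin-3-yl)acetate F2.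
- Saponification (LiOH, THF/H2O) should give 2-(3-pentyl-1,5-dihydro-3H-2,4-benzodioxepin-3-yl)acetic acid F3.
- N-Hydroxyphthalimide and DIC should give 1,3-dioxoisoindolin-2-yl 2-(3-pentyl-1,5-dihydro-3H-2,4-benzodioxepin-3-yl)acetate F4.
- Coupling of F4 with 17 under the conditions of step 15 should give benzyl 4-({2-(benzyloxy)-4-methoxy-6-[(3-pentyl-1,5-dihydro-3H-2,4-benzodioxepin-3-yl)methyl]benzoyl}oxy)-2-methoxy-6-pentylbenzoate F5.
- One hydrogenolysis (H2, Pd/C, EtOAc) then cleaves the benzyl ether, the benzyl ester and a benzylic C–O bond of the ketal; the resulting hemiketal collapses to the ketone, giving 24 directly.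

Step 11. Acylation at the doubly ortho-substituted carbonyl may be slow enough that hydrolysis or decomposition of the activated acid wins. The fallback sets out from 5 (and uses 15) and returns at 17; it esterifies before the ortho benzyl group is in place and by an acylium-type pathway.
- Pinnick oxidation of 5 (NaClO2, NaH2PO4, 2-methyl-2-butene) should give 2-bromo-6-hydroxy-4-methoxybenzoic acid F6.
- Trifluoroacetic anhydride in toluene at rt converts F6 into 2-bromo-6-hydroxy-4-methoxybenzoic trifluoroacetic anhydride F7, which is not isolated and acylates 15 to give benzyl 4-[(2-bromo-6-hydroxy-4-methoxybenzoyl)oxy]-2-methoxy-6-pentylbenzoate F8.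
- Benzylation of the chelated phenol of F8 (BnBr, K2CO3, DMF) rejoins the route at 17.

**Further compounds**

F1 | step 15 | benzyl 4-({2-(benzyloxy)-6-[(1E)-hept-1-en-1-yl]-4-methoxybenzoyl}oxy)-2-methoxy-6-pentylbenzoate | CCCCC/C=C/c1cc(OC)cc(OCc2ccccc2)c1C(=O)Oc1cc(CCCCC)c(C(=O)OCc2ccccc2)c(OC)c1
F2 | step 16 | ethyl 2-(3-pentyl-1,5-dihydro-3H-2,4-benzodioxepin-3-yl)acetate | CCCCCC1(CC(=O)OCC)OCc2ccccc2CO1
F3 | step 16 | 2-(3-pentyl-1,5-dihydro-3H-2,4-benzodioxepin-3-yl)acetic acid | CCCCCC1(CC(=O)O)OCc2ccccc2CO1
F4 | step 16 | 1,3-dioxoisoindolin-2-yl 2-(3-pentyl-1,5-dihydro-3H-2,4-benzodioxepin-3-yl)acetate | CCCCCC1(CC(=O)ON2C(=O)c3ccccc3C2=O)OCc2ccccc2CO1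
F5 | step 16 | benzyl 4-({2-(benzyloxy)-4-methoxy-6-[(3-pentyl-1,5-dihydro-3H-2,4-benzodioxepin-3-yl)methyl]benzoyl}oxy)-2-methoxy-6-pentylbenzoate | CCCCCC1(Cc2cc(OC)cc(OCc3ccccc3)c2C(=O)Oc2cc(CCCCC)c(C(=O)OCc3ccccc3)c(OC)c2)OCc2ccccc2CO1
F6 | step 11 | 2-bromo-6-hydroxy-4-methoxybenzoic acid | OC(=O)c1c(Br)cc(OC)cc1O
F7 | step 11 | 2-bromo-6-hydroxy-4-methoxybenzoic trifluoroacetic anhydride | O=C(OC(=O)C(F)(F)F)c1c(Br)cc(OC)cc1O
F8 | step 11 | benzyl 4-[(2-bromo-6-hydroxy-4-methoxybenzoyl)oxy]-2-methoxy-6-pentylbenzoate | CCCCCc1cc(OC(=O)c2c(Br)cc(OC)cc2O)cc(OC)c1C(=O)OCc1ccccc1
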